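The seven-membered ring (C1–C6 and C10, bicyclo[4.3.1]decane numbering) carries the whole plan: C10–C1–C2, with the ester on C2 and oxygen on C1, is read as a siloxyvinyl carbenoid, and C3–C6 as a diene. Tying the C2 carboxyl to the oxygen of the side-chain CH2O as a temporary δ-lactone makes the event intramolecular. One rhodium-catalysed cyclopropanation/Cope cascade (a formal [4+3] cycloaddition) forms C2–C3 and C6–C10, sets C3 and the quaternary C6, and leaves C1 as a masked ketone. Its precursor is an acyclic (3E,5Z)-trienyl 2-diazo-3-siloxybut-3-enoate. A samarium diiodide ketone–enone coupling later closes the C1–C9 bridge.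

Key step: step 7

Remark on the chemistry: 1 is used as the racemate, so 2, 3 and 6–9 are racemic and 10–12 are pairs of epimers at the oxygen-bearing allylic carbon, a centre erased in step 9; absolute configuration rests on catalyst control in step 7, where Rh2(S-PTAD)4 is assumed to select the alkene face leading to the enantiomer drawn (otherwise Rh2(R-PTAD)4 would be taken).

Step 1
Reactants: 1 pent-1-en-4-yn-3-ol (racemic)
Product: 2 (1Z)-1-iodo-2-methylpenta-1,4-dien-3-ol
Conditions: MeMgBr (2.5 equiv), CuI (10 mol%), Et2O, −10 °C to rt; then I2, −60 to 0 °C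
Reagents that add atoms: methylmagnesium bromide C[Mg]Br; iodine II
Why: Copper-catalysed anti-carbomagnesiation of the propargylic magnesium alkoxide puts methyl on the internal alkyne carbon and magnesium on the terminal carbon cis to the carbinol (five-membered chelate), so iodinolysis with retention should give the (Z)-alkenyl iodide, the carbinol centre staying racemic.

Step 2
Reactants: 2 (1Z)-1-iodo-2-methylpenta-1,4-dien-3-ol
Product: 3 tert-butyl{[(1Z)-1-iodo-2-methylpenta-1,4-dien-3-yl]oxy}dimethylsilane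
Conditions: TBSCl, imidazole, DMF, rt
Reagents that add atoms: tert-butyldimethylsilyl chloride CC(C)(C)[Si](C)(C)Cl
Why: Standard silyl ether protection of the secondary allylic alcohol masks the hydroxyl against the later acylation and carbenoid steps.

Step 3
Reactants: 4 but-3-yn-1-ol
Product: 5 (3E)-4-(4,4,5,5-tetramethyl-1,3,2-dioxaborolan-2-yl)but-3-en-1-ol
Conditions: pinacolborane (2.2 equiv), Cp2Zr(H)Cl (5 mol%), Et3N (10 mol%), neat, 60 °C; aqueous work-up
Reagents that add atoms: pinacolborane [BH]1OC(C)(C)C(C)(C)O1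
Why: Zirconium-catalysed syn-hydroboration of the terminal alkyne is anti-Markovnikov and should give the (E)-alkenylboronate, the O-boryl group formed at the hydroxyl being hydrolysed on work-up.

Step 4
Reactants: 3 tert-butyl{[(1Z)-1-iodo-2-methylpenta-1,4-dien-3-yl]oxy}dimethylsilane; 5 (3E)-4-(4,4,5,5-tetramethyl-1,3,2-dioxaborolan-2-yl)but-3-en-1-ol
Product: 6 (3E,5Z)-7-[(tert-butyldimethylsilyl)oxy]-6-methylnona-3,5,8-trien-1-ol
Conditions: Pd(dppf)Cl2 (5 mol%), K3PO4 (3 equiv), THF–H2O, rt
Reagents that add atoms: none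
Why: Suzuki–Miyaura coupling proceeds with retention at both alkenyl partners, so the (3E,5Z)-diene should result, with the silyloxyallyl group cis and the methyl trans to C4 of the chain.

Step 5
Reactants: 6 (3E,5Z)-7-[(tert-butyldimethylsilyl)oxy]-6-methylnona-3,5,8-trien-1-ol
Product: 8 (3E,5Z)-7-[(tert-butyldimethylsilyl)oxy]-6-methylnona-3,5,8-trien-1-yl 2-diazo-3-oxobutanoate, via acetoacetate 7 (not isolated)
Conditions: diketene, DMAP (cat.), Et3N, MeCN, 0 °C; then 4-acetamidobenzenesulfonyl azide, Et3N, 0 °C to rt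
Reagents that add atoms: diketene C=C1CC(=O)O1; 4-acetamidobenzenesulfonyl azide CC(=O)Nc1ccc(cc1)S(=O)(=O)N=[N+]=[N-]
Why: Diketene acetoacetylates the primary alcohol at 0 °C (no heating of the Z-diene) and Regitz diazo transfer to the active methylene then installs the diazo group in the same flask.

Step 6
Reactants: 8 (3E,5Z)-7-[(tert-butyldimethylsilyl)oxy]-6-methylnona-3,5,8-trien-1-yl 2-diazo-3-oxobutanoate
Product: 9 (3E,5Z)-7-[(tert-butyldimethylsilyl)oxy]-6-methylnona-3,5,8-trien-1-yl 3-[(tert-butyldimethylsilyl)oxy]-2-diazobut-3-enoate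
Conditions: TBSOTf, Et3N, CH2Cl2, 0 °C
Reagents that add atoms: tert-butyldimethylsilyl trifluoromethanesulfonate CC(C)(C)[Si](C)(C)OS(=O)(=O)C(F)(F)F
Why: Soft enolization of the acetyl group (O-silylation) gives the 2-siloxyvinyl diazoacetate, the usual precursor of siloxyvinyl carbenoids.

Step 7
Reactants: 9 (3E,5Z)-7-[(tert-butyldimethylsilyl)oxy]-6-methylnona-3,5,8-trien-1-yl 3-[(tert-butyldimethylsilyl)oxy]-2-diazobut-3-enoate
Product: 11 (4aR,7S)-9-[(tert-butyldimethylsilyl)oxy]-7-{1-[(tert-butyldimethylsilyl)oxy]prop-2-en-1-yl}-7-methyl-4,4a,7,8-tetrahydrocyclohepta[c]pyran-1(3H)-one, via cis-divinylcyclopropane 10 (not isolated)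
Conditions: Rh2(S-PTAD)4 (1 mol%), hexanes–toluene, slow addition of 9 (high dilution), 0 °C to rt; then 80 °C
Reagents that add atoms: none
Why: Loss of N2 gives the rhodium siloxyvinylcarbenoid, which cyclopropanates the proximal (3E)-alkene through a six-membered lactone-forming transition state (C2–C3 and a transient C2–C4 bond; numbering of the target) to the cis-fused cyclopropane lactone 10; because the alkene is E, the dienyl residue on C4 lies trans to the tether and hence cis to the siloxyvinyl group, so 10 is a cis-divinylcyclopropane that should undergo Cope rearrangement through the boat transition state on warming, forming C6–C10 while the strained C2–C4 bond breaks. The closest known reaction type is the tandem cyclopropanation/Cope rearrangement of vinyldiazoacetates with dienes (formal [4+3] cycloaddition), including its intramolecular form with dienyl esters and the use of Rh2(S-PTAD)4 with 2-siloxyvinyldiazoacetates. The lactone ring closes during carbene transfer with the attacked alkene carbon C3 inside the new six-membered ring, and the seven-membered ring closes by the [3,3] shift. C3 is set by the alkene face that the chiral catalyst selects, and the quaternary C6 follows stereospecifically: in the boat the (5Z)-silyloxyallyl group must point inward and the methyl outward, which places the methyl cis to the tether CH2 on C3, as in the target. The step needs site selectivity for the (3E)-alkene over the trisubstituted alkene and the remote vinyl group, which the short tether and slow addition at high dilution should secure, and enantioselectivity, which rests on the catalyst.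

Step 8
Reactants: 11 (4aR,7S)-9-[(tert-butyldimethylsilyl)oxy]-7-{1-[(tert-butyldimethylsilyl)oxy]prop-2-en-1-yl}-7-methyl-4,4a,7,8-tetrahydrocyclohepta[c]pyran-1(3H)-one
Product: 12 (4aR,7S,9aS)-7-(1-hydroxyprop-2-en-1-yl)-7-methyl-4,4a,7,8-tetrahydrocyclohepta[c]pyran-1,9(3H,9aH)-dione
Conditions: HF·pyridine, pyridine, THF, 0 °C to rt
Reagents that add atoms: none
Why: Fluoride-mediated desilylation unmasks the C1 ketone (target numbering) and the allylic alcohol, and the new epimerizable C2 centre of the β-keto lactone should settle under thermodynamic control in the trans ring fusion (carbonyl trans to the C3 substituent) that the target needs.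

Step 9
Reactants: 12 (4aR,7S,9aS)-7-(1-hydroxyprop-2-en-1-yl)-7-methyl-4,4a,7,8-tetrahydrocyclohepta[c]pyran-1,9(3H,9aH)-dione
Product: 13 (4aR,7S,9aS)-7-methyl-7-(prop-2-enoyl)-4,4a,7,8-tetrahydrocyclohepta[c]pyran-1,9(3H,9aH)-dione
Conditions: Dess–Martin periodinane, NaHCO3, CH2Cl2, 0 °C
Reagents that add atoms: none
Why: Dess–Martin oxidation of the secondary allylic alcohol gives the vinyl ketone and erases the epimeric carbinol centre under conditions mild enough for the enolizable β-keto lactone.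

Step 10
Reactants: 13 (4aR,7S,9aS)-7-methyl-7-(prop-2-enoyl)-4,4a,7,8-tetrahydrocyclohepta[c]pyran-1,9(3H,9aH)-dione
Product: 14 tricyclic hydroxy keto lactone (δ-lactone of 1-hydroxy-3-(2-hydroxyethyl)-6-methyl-7-oxobicyclo[4.3.1]dec-4-ene-2-carboxylic acid; C1, C2, C3 and C6 configured as in the target)
Conditions: SmI2 (2.5 equiv), (CF3)2CHOH (2 equiv), THF–HMPA, −78 °C
Reagents that add atoms: none
Why: Samarium diiodide-mediated reductive ketone–enone coupling (ketyl–olefin cyclization) should join C1 to the enone β-carbon C9 by six-membered ring closure, the tether on C6 allowing bond formation on one face only so that the C1 hydroxyl configuration is relayed from C6, and protonation of the samarium enolate leaves the C7 ketone.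

Step 11
Reactants: 14 tricyclic hydroxy keto lactone (dec-4-ene)
Product: 15 saturated tricyclic hydroxy keto lactone (δ-lactone of 1-hydroxy-3-(2-hydroxyethyl)-6-methyl-7-oxobicyclo[4.3.1]decane-2-carboxylic acid)
Conditions: H2 (1 atm), Pd/C (10%), EtOAc, rt
Reagents that add atoms: none
Why: Catalytic hydrogenation saturates the only C=C bond (C4=C5), creates no stereocentre and leaves ketone, lactone and tertiary alcohol untouched.

Step 12
Reactants: 15 saturated tricyclic hydroxy keto lactone
Product: 16 methyl (1S,2S,3S,6R)-1-hydroxy-3-(2-hydroxyethyl)-6-methyl-7-oxobicyclo[4.3.1]decane-2-carboxylate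
Conditions: MeOH, HCl (cat.), 0 °C to rt; NaHCO3 quench
Reagents that add atoms: methanol CO
Why: Acid-catalysed transesterification opens the δ-lactone to methyl ester and primary alcohol without the basic conditions that could trigger retro-aldol cleavage of the tertiary β-hydroxy ester, and the product is oxidized at once to forestall relactonization.

Step 13
Reactants: 16 methyl (1S,2S,3S,6R)-1-hydroxy-3-(2-hydroxyethyl)-6-methyl-7-oxobicyclo[4.3.1]decane-2-carboxylate
Product: 17 methyl (1S,2S,3S,6R)-1-hydroxy-6-methyl-7-oxo-3-(2-oxoethyl)bicyclo[4.3.1]decane-2-carboxylate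
Conditions: Dess–Martin periodinane, NaHCO3, CH2Cl2, 0 °C
Reagents that add atoms: none
Why: Dess–Martin oxidation converts the primary alcohol into the aldehyde, which cannot relactonize, while the tertiary alcohol is inert.

Step 14
Reactants: 18 2-methylbut-3-en-2-ol
Product: 19 (2E)-4-hydroxy-4-methylpent-2-enal
Conditions: crotonaldehyde (3 equiv), second-generation Hoveyda–Grubbs catalyst RuCl2(H2IMes)(=CH-C6H4-2-OiPr) (2 mol%), CH2Cl2, 40 °C
Reagents that add atoms: (E)-crotonaldehyde C/C=C/C=O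
Why: Olefin cross-metathesis of the tertiary allylic alcohol with crotonaldehyde should give the (E)-enal under thermodynamic control with loss of propene.

Step 15
Reactants: 17 methyl (1S,2S,3S,6R)-1-hydroxy-6-methyl-7-oxo-3-(2-oxoethyl)bicyclo[4.3.1]decane-2-carboxylate; 19 (2E)-4-hydroxy-4-methylpent-2-enal
Product: 20 methyl (1S,2S,3R,6R)-1-hydroxy-3-[(2E,4E)-6-hydroxy-6-methyl-1-oxohepta-2,4-dien-2-yl]-6-methyl-7-oxobicyclo[4.3.1]decane-2-carboxylate
Conditions: 19 (2.5 equiv), pyrrolidine (20 mol%), PhCO2H (20 mol%), toluene, rt to 40 °C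
Reagents that add atoms: none
Why: Amine-catalysed crossed aldol condensation (enamine of 17 adding to the non-enolizable enal 19, then elimination) should give the 2-substituted dienal as the (E)-isomer, formyl trans to the new chain, which is the thermodynamically preferred geometry and puts the chain cis to the ring carbon as in the target.

Step 16
Reactants: 20 methyl (1S,2S,3R,6R)-1-hydroxy-3-[(2E,4E)-6-hydroxy-6-methyl-1-oxohepta-2,4-dien-2-yl]-6-methyl-7-oxobicyclo[4.3.1]decane-2-carboxylate
Product: 21 methyl (1S,2S,3R,6R,7S)-3-[(2E,4E)-1,6-dihydroxy-6-methylhepta-2,4-dien-2-yl]-1,7-dihydroxy-6-methylbicyclo[4.3.1]decane-2-carboxylate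
Conditions: NaBH4, CeCl3·7H2O, MeOH, −40 to 0 °C
Reagents that add atoms: none
Why: Luche reduction reduces the dienal 1,2 and the C7 ketone, where hydride should enter axially on the face opposite the four-carbon bridge (C2–C5) to give the equatorial C7 alcohol cis to C5 (substrate control).

Step 17
Reactants: 21 methyl (1S,2S,3R,6R,7S)-3-[(2E,4E)-1,6-dihydroxy-6-methylhepta-2,4-dien-2-yl]-1,7-dihydroxy-6-methylbicyclo[4.3.1]decane-2-carboxylate
Product: 22 methyl (1S,2S,3R,6R,7S)-3-[(2E,4E)-1-(acetyloxy)-6-hydroxy-6-methylhepta-2,4-dien-2-yl]-1,7-dihydroxy-6-methylbicyclo[4.3.1]decane-2-carboxylate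
Conditions: Ac2O (1.1 equiv), pyridine, CH2Cl2, 0 °C
Reagents that add atoms: acetic anhydride CC(=O)OC(C)=O
Why: Acetylation under mild base is selective for the primary allylic alcohol over the hindered secondary and the two tertiary alcohols (steric differentiation) and is run at once so that the hydroxy ester does not lactonize.

Compound list
1 | pent-1-en-4-yn-3-ol (racemic) | C=CC(O)C#C | starting material
2 | (1Z)-1-iodo-2-methylpenta-1,4-dien-3-ol (racemic at C3) | I/C=C(C)\C(O)C=C | intermediate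
3 | tert-butyl{[(1Z)-1-iodo-2-methylpenta-1,4-dien-3-yl]oxy}dimethylsilane (racemic) | I/C=C(C)\C(O[Si](C)(C)C(C)(C)C)C=C | intermediate
4 | but-3-yn-1-ol | C#CCCO | starting material
5 | (3E)-4-(4,4,5,5-tetramethyl-1,3,2-dioxaborolan-2-yl)but-3-en-1-ol | OCC/C=C/B1OC(C)(C)C(C)(C)O1 | intermediate
6 | (3E,5Z)-7-[(tert-butyldimethylsilyl)oxy]-6-methylnona-3,5,8-trien-1-ol (racemic at C7) | OCC/C=C/C=C(C)\C(O[Si](C)(C)C(C)(C)C)C=C | intermediate
7 | (3E,5Z)-7-[(tert-butyldimethylsilyl)oxy]-6-methylnona-3,5,8-trien-1-yl 3-oxobutanoate (racemic) | CC(=O)CC(=O)OCC/C=C/C=C(C)\C(O[Si](C)(C)C(C)(C)C)C=C | intermediate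
8 | (3E,5Z)-7-[(tert-butyldimethylsilyl)oxy]-6-methylnona-3,5,8-trien-1-yl 2-diazo-3-oxobutanoate (racemic) | CC(=O)C(=[N+]=[N-])C(=O)OCC/C=C/C=C(C)\C(O[Si](C)(C)C(C)(C)C)C=C | intermediate
9 | (3E,5Z)-7-[(tert-butyldimethylsilyl)oxy]-6-methylnona-3,5,8-trien-1-yl 3-[(tert-butyldimethylsilyl)oxy]-2-diazobut-3-enoate (racemic) | C=C(O[Si](C)(C)C(C)(C)C)C(=[N+]=[N-])C(=O)OCC/C=C/C=C(C)\C(O[Si](C)(C)C(C)(C)C)C=C | intermediate
10 | 1-{1-[(tert-butyldimethylsilyl)oxy]ethenyl}-7-{(1Z)-3-[(tert-butyldimethylsilyl)oxy]-2-methylpenta-1,4-dien-1-yl}-3-oxabicyclo[4.1.0]heptan-2-one, the two alkenyl groups cis on the cyclopropane and anti to the lactone ring; both epimers at the silyloxy carbon | O=C1OCC[C@@H]2[C@@H](/C=C(C)\C(O[Si](C)(C)C(C)(C)C)C=C)[C@]12C(O[Si](C)(C)C(C)(C)C)=C | intermediate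
11 | (4aR,7S)-9-[(tert-butyldimethylsilyl)oxy]-7-{1-[(tert-butyldimethylsilyl)oxy]prop-2-en-1-yl}-7-methyl-4,4a,7,8-tetrahydrocyclohepta[c]pyran-1(3H)-one, 7-methyl cis to C4; both epimers at the silyloxy carbon | O=C1OCC[C@@H]2C=C[C@@](C)(C(O[Si](C)(C)C(C)(C)C)C=C)CC(O[Si](C)(C)C(C)(C)C)=C12 | intermediate
12 | (4aR,7S,9aS)-7-(1-hydroxyprop-2-en-1-yl)-7-methyl-4,4a,7,8-tetrahydrocyclohepta[c]pyran-1,9(3H,9aH)-dione, trans-fused; both epimers at the carbinol | O=C1OCC[C@@H]2C=C[C@@](C)(C(O)C=C)CC(=O)[C@@H]12 | intermediate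
13 | (4aR,7S,9aS)-7-methyl-7-(prop-2-enoyl)-4,4a,7,8-tetrahydrocyclohepta[c]pyran-1,9(3H,9aH)-dione, trans-fused | O=C1OCC[C@@H]2C=C[C@@](C)(C(=O)C=C)CC(=O)[C@@H]12 | intermediate
14 | δ-lactone (C2 carboxyl to the hydroxyethyl oxygen) of 1-hydroxy-3-(2-hydroxyethyl)-6-methyl-7-oxobicyclo[4.3.1]dec-4-ene-2-carboxylic acid; H-2 and H-3 trans; C1, C2, C3, C6 as in the target | O=C1OCC[C@@H]2C=C[C@]3(C)C[C@@](O)(CCC3=O)[C@@H]12 | intermediate
15 | δ-lactone (C2 carboxyl to the hydroxyethyl oxygen) of 1-hydroxy-3-(2-hydroxyethyl)-6-methyl-7-oxobicyclo[4.3.1]decane-2-carboxylic acid; C1, C2, C3, C6 as in the target | O=C1OCC[C@@H]2CC[C@]3(C)C[C@@](O)(CCC3=O)[C@@H]12 | intermediate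
16 | methyl (1S,2S,3S,6R)-1-hydroxy-3-(2-hydroxyethyl)-6-methyl-7-oxobicyclo[4.3.1]decane-2-carboxylate | COC(=O)[C@H]1[C@H](CCO)CC[C@]2(C)C[C@@]1(O)CCC2=O | intermediate
17 | methyl (1S,2S,3S,6R)-1-hydroxy-6-methyl-7-oxo-3-(2-oxoethyl)bicyclo[4.3.1]decane-2-carboxylate | COC(=O)[C@H]1[C@H](CC=O)CC[C@]2(C)C[C@@]1(O)CCC2=O | intermediate
18 | 2-methylbut-3-en-2-ol | C=CC(C)(C)O | starting material
19 | (2E)-4-hydroxy-4-methylpent-2-enal | O=C/C=C/C(C)(C)O | intermediate
20 | methyl (1S,2S,3R,6R)-1-hydroxy-3-[(2E,4E)-6-hydroxy-6-methyl-1-oxohepta-2,4-dien-2-yl]-6-methyl-7-oxobicyclo[4.3.1]decane-2-carboxylate | COC(=O)[C@H]1[C@H](/C(=C\C=C\C(C)(C)O)C=O)CC[C@]2(C)C[C@@]1(O)CCC2=O | intermediate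
21 | methyl (1S,2S,3R,6R,7S)-3-[(2E,4E)-1,6-dihydroxy-6-methylhepta-2,4-dien-2-yl]-1,7-dihydroxy-6-methylbicyclo[4.3.1]decane-2-carboxylate | COC(=O)[C@H]1[C@H](/C(=C\C=C\C(C)(C)O)CO)CC[C@]2(C)C[C@@]1(O)CC[C@@H]2O | intermediate
22 | methyl (1S,2S,3R,6R,7S)-3-[(2E,4E)-1-(acetyloxy)-6-hydroxy-6-methylhepta-2,4-dien-2-yl]-1,7-dihydroxy-6-methylbicyclo[4.3.1]decane-2-carboxylate | COC(=O)[C@H]1[C@H](/C(=C\C=C\C(C)(C)O)COC(C)=O)CC[C@]2(C)C[C@@]1(O)CC[C@@H]2O | target

Total step count: 17. Longest linear sequence: 15 steps (steps 1, 2, 4–13, 15–17).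

Steps most likely to fail

1. Step 7. What may go wrong: poor facial discrimination in carbene transfer to an (E)-alkene held in a six-membered tether (low enantiomeric purity), diversion of the carbenoid to the remote vinyl group or to dimerization, and a slow Cope shift because the silyloxyallyl group must sit inward in the boat. Fallback, setting out from 8 and coming back at 11: carbene transfer and sigmatropic shift would be separated. The acceptor/acceptor diazo ester 8 would be cyclized with the chiral cobalt porphyrin catalyst Co(3,5-DitBu-ChenPhyrin) (divalent cobalt), a catalyst class known for enantioselective intramolecular cyclopropanation of (E)-alkenes by such diazo esters, to give the acetylcyclopropane lactone 1-acetyl-7-{(1Z)-3-[(tert-butyldimethylsilyl)oxy]-2-methylpenta-1,4-dien-1-yl}-3-oxabicyclo[4.1.0]heptan-2-one F1. Soft enolization of the acetyl group (TBSOTf, Et3N, CH2Cl2, 0 °C) would then give the siloxyvinyl compound 10, which should rearrange to 11 on warming to 80 °C.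

2. Step 10. What may go wrong: simple conjugate reduction of the enone, reductive aldol closure through the enone α-carbon (five-membered ring) in place of β-coupling, or reaction through the minor C2 epimer of the β-keto lactone. Fallback, setting out from 11 and coming back at 14: the bridge would be closed by a Barbier addition of an alkyl iodide. Hydroboration of the terminal vinyl group of 11 (9-BBN, THF; NaBO3·4H2O) would give the primary alcohol (4aR,7S)-9-[(tert-butyldimethylsilyl)oxy]-7-{1-[(tert-butyldimethylsilyl)oxy]-3-hydroxypropyl}-7-methyl-4,4a,7,8-tetrahydrocyclohepta[c]pyran-1(3H)-one F2. Appel iodination (I2, PPh3, imidazole) would give the iodide (4aR,7S)-9-[(tert-butyldimethylsilyl)oxy]-7-{1-[(tert-butyldimethylsilyl)oxy]-3-iodopropyl}-7-methyl-4,4a,7,8-tetrahydrocyclohepta[c]pyran-1(3H)-one F3. Selective cleavage of the silyl enol ether (TBAF, AcOH, THF, 0 °C) would give the β-keto lactone (4aR,7S,9aS)-7-{1-[(tert-butyldimethylsilyl)oxy]-3-iodopropyl}-7-methyl-4,4a,7,8-tetrahydrocyclohepta[c]pyran-1,9(3H,9aH)-dione F4. Samarium Barbier cyclization (SmI2, HMPA, THF, −78 °C to rt) would give the bridged tertiary alcohol, the 7-O-silyl ether of the 1,7-dihydroxy tricyclic lactone F5. Desilylation (HF·pyridine) would give the 1,7-dihydroxy tricyclic lactone F6, and Dess–Martin oxidation of its secondary alcohol would give 14.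

3. Step 15. What may go wrong: conjugate addition of the enamine to the enal, or self-condensation of 17, competing with 1,2-addition and dehydration. Fallback, setting out from 17 and coming back at 20: the trisubstituted alkene would be made by cross-coupling. α-Methylenation of 17 (aqueous formaldehyde, pyrrolidine, propionic acid) would give methyl (1S,2S,3R,6R)-1-hydroxy-6-methyl-7-oxo-3-(3-oxoprop-1-en-2-yl)bicyclo[4.3.1]decane-2-carboxylate F7. Bromine addition (Br2, CH2Cl2, −78 °C) would give methyl (1S,2S,3R,6R)-3-(1,2-dibromo-3-oxopropan-2-yl)-1-hydroxy-6-methyl-7-oxobicyclo[4.3.1]decane-2-carboxylate F8, which is not isolated; dehydrobromination with Et3N would give methyl (1S,2S,3R,6R)-3-[(1E)-1-bromo-3-oxoprop-1-en-2-yl]-1-hydroxy-6-methyl-7-oxobicyclo[4.3.1]decane-2-carboxylate F9. Suzuki–Miyaura coupling of F9 with (E)-2-methyl-4-(4,4,5,5-tetramethyl-1,3,2-dioxaborolan-2-yl)but-3-en-2-ol (Pd(dppf)Cl2, K3PO4, THF–H2O) would then give 20 with retention of the alkene geometry.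

Further compounds
F1 | step 7 | 1-acetyl-7-{(1Z)-3-[(tert-butyldimethylsilyl)oxy]-2-methylpenta-1,4-dien-1-yl}-3-oxabicyclo[4.1.0]heptan-2-one (acetyl and dienyl cis) | O=C1OCC[C@@H]2[C@@H](/C=C(C)\C(O[Si](C)(C)C(C)(C)C)C=C)[C@]12C(C)=O
F2 | step 10 | (4aR,7S)-9-[(tert-butyldimethylsilyl)oxy]-7-{1-[(tert-butyldimethylsilyl)oxy]-3-hydroxypropyl}-7-methyl-4,4a,7,8-tetrahydrocyclohepta[c]pyran-1(3H)-one | O=C1OCC[C@@H]2C=C[C@@](C)(C(O[Si](C)(C)C(C)(C)C)CCO)CC(O[Si](C)(C)C(C)(C)C)=C12
F3 | step 10 | (4aR,7S)-9-[(tert-butyldimethylsilyl)oxy]-7-{1-[(tert-butyldimethylsilyl)oxy]-3-iodopropyl}-7-methyl-4,4a,7,8-tetrahydrocyclohepta[c]pyran-1(3H)-one | O=C1OCC[C@@H]2C=C[C@@](C)(C(O[Si](C)(C)C(C)(C)C)CCI)CC(O[Si](C)(C)C(C)(C)C)=C12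
F4 | step 10 | (4aR,7S,9aS)-7-{1-[(tert-butyldimethylsilyl)oxy]-3-iodopropyl}-7-methyl-4,4a,7,8-tetrahydrocyclohepta[c]pyran-1,9(3H,9aH)-dione | O=C1OCC[C@@H]2C=C[C@@](C)(C(O[Si](C)(C)C(C)(C)C)CCI)CC(=O)[C@@H]12
F5 | step 10 | δ-lactone of 7-[(tert-butyldimethylsilyl)oxy]-1-hydroxy-3-(2-hydroxyethyl)-6-methylbicyclo[4.3.1]dec-4-ene-2-carboxylic acid (both C7 epimers) | O=C1OCC[C@@H]2C=C[C@]3(C)C[C@@](O)(CCC3O[Si](C)(C)C(C)(C)C)[C@@H]12
F6 | step 10 | δ-lactone of 1,7-dihydroxy-3-(2-hydroxyethyl)-6-methylbicyclo[4.3.1]dec-4-ene-2-carboxylic acid (both C7 epimers) | O=C1OCC[C@@H]2C=C[C@]3(C)C[C@@](O)(CCC3O)[C@@H]12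
F7 | step 15 | methyl (1S,2S,3R,6R)-1-hydroxy-6-methyl-7-oxo-3-(3-oxoprop-1-en-2-yl)bicyclo[4.3.1]decane-2-carboxylate | COC(=O)[C@H]1[C@H](C(=C)C=O)CC[C@]2(C)C[C@@]1(O)CCC2=O
F8 | step 15 | methyl (1S,2S,3R,6R)-3-(1,2-dibromo-3-oxopropan-2-yl)-1-hydroxy-6-methyl-7-oxobicyclo[4.3.1]decane-2-carboxylate (both epimers at the brominated carbon) | COC(=O)[C@H]1[C@H](C(Br)(CBr)C=O)CC[C@]2(C)C[C@@]1(O)CCC2=O
F9 | step 15 | methyl (1S,2S,3R,6R)-3-[(1E)-1-bromo-3-oxoprop-1-en-2-yl]-1-hydroxy-6-methyl-7-oxobicyclo[4.3.1]decane-2-carboxylate | COC(=O)[C@H]1[C@H](/C(=C\Br)C=O)CC[C@]2(C)C[C@@]1(O)CCC2=O
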